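**Strategy.** Ring A and the dihydrofuran ring are disconnected together: C3a–C7a, C6–C7 and C7–O are all made by one gold-catalysed furan–yne cycloisomerisation. The step exploits the substitution of ring A, in which O1 sits on C7a beside an oxygen on C7, C4 and C6 carry hydrogen and C5 the allyl group; this is exactly what a 4-allylfuran-2-yl ring on C3 and a terminal ethynyl ether on the C2 oxygen deliver. The precursor is therefore the ethynyl ether of a syn 1-aryl-2-furyl-3-(eugenyloxy)propanol, whose two stereocentres come from an Evans aldol and pass through the cascade untouched; O-methylation and MOM removal finish the target.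

Key step: step 10

Assumption: allyltributylstannane and the common reagents are taken as commercial; the transient arene oxide 21 is drawn without configuration at its two epoxide carbons, because both epimers collapse to the same phenol; locants are those of the dihydrobenzofuran (O1, C2, C3, C3a, C4 to C7, C7a), with primed locants for the furan.

The target is the trans (2S,3R) compound. The trans ring corresponds to a syn (1S,2R) open-chain alcohol, and this is the sense that the (S)-4-benzyl auxiliary delivers.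

## Route

**Step 1**
Reactants: 1 4-bromofuran-2-carbaldehyde
Product: 2 4-allylfuran-2-carbaldehyde
Conditions: allylSnBu3 (1.2 equiv), Pd(PPh3)4 (5 mol %), toluene, 100 °C
Reagents that add atoms: allyltributylstannane, C=CC[Sn](CCCC)(CCCC)CCCC
Why: Stille coupling of the furyl bromide under zerovalent palladium needs no base, so the aldehyde should survive while the allyl group is placed on C4' of the furan.

**Step 2**
Reactants: 2 4-allylfuran-2-carbaldehyde
Product: 3 4-allyl-2-(2,2-dibromovinyl)furan
Conditions: CBr4 (1.5 equiv), PPh3 (3 equiv), CH2Cl2, 0 °C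
Reagents that add atoms: carbon tetrabromide, BrC(Br)(Br)Br
Why: Wittig-type dibromomethylenation of the aldehyde (first stage of the Corey–Fuchs reaction) is routine for furfurals and leaves the allyl alkene alone.

**Step 3**
Reactants: 3 4-allyl-2-(2,2-dibromovinyl)furan (1.3 equiv); 4 (S)-4-benzyloxazolidin-2-one
Product: 5 (S)-3-[(4-allylfuran-2-yl)ethynyl]-4-benzyloxazolidin-2-one
Conditions: CuI (12 mol %), MeNHCH2CH2NHMe (18 mol %), Cs2CO3 (4 equiv), 1,4-dioxane, 60 °C
Reagents that add atoms: none
Why: Copper-catalysed N-alkynylation of an oxazolidinone by a gem-dibromoalkene (Ullmann–Goldberg-type C–N coupling with loss of two HBr) is an established ynamide synthesis and does not touch the stereocentre of the auxiliary.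

**Step 4**
Reactants: 5 (S)-3-[(4-allylfuran-2-yl)ethynyl]-4-benzyloxazolidin-2-one
Product: 6 (S)-3-[(4-allylfuran-2-yl)acetyl]-4-benzyloxazolidin-2-one
Conditions: TsOH·H2O (10 mol %), H2O (5 equiv), MeCN, rt
Reagents that add atoms: water, O
Why: Acid-catalysed hydration of an ynamide proceeds by protonation at the furyl-bearing carbon to a keteniminium ion that takes up water at the nitrogen-bearing carbon, so only the N-acyl oxazolidinone can form.

**Step 5**
Reactants: 7 vanillin
Product: 8 3-methoxy-4-(methoxymethoxy)benzaldehyde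
Conditions: MOMCl (1.3 equiv), iPr2NEt (2 equiv), CH2Cl2, 0 °C to rt
Reagents that add atoms: chloromethyl methyl ether, COCCl
Why: Williamson-type O-alkylation gives an acetal protecting group that tolerates the boron aldol, hydride, KH and n-BuLi used later and leaves under mild acid.

**Step 6**
Reactants: 6 (S)-3-[(4-allylfuran-2-yl)acetyl]-4-benzyloxazolidin-2-one; 8 3-methoxy-4-(methoxymethoxy)benzaldehyde
Product: 11 (S)-4-benzyl-3-[(2R,3S)-2-(4-allylfuran-2-yl)-3-hydroxy-3-(3-methoxy-4-(methoxymethoxy)phenyl)propanoyl]oxazolidin-2-one, via dibutylboron Z-enolate 9 (not isolated), via dibutylboron aldolate 10 (not isolated)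
Conditions: Bu2BOTf (1.2 equiv), iPr2NEt (1.4 equiv), CH2Cl2, −78 to 0 °C; 8, −78 to 0 °C; pH 7 buffer, MeOH, 30% H2O2, 0 °C
Reagents that add atoms: none
Why: Evans syn aldol: the boron Z-enolate reacts through a closed Zimmerman–Traxler transition state on the face away from the benzyl group of the (S)-auxiliary, which sets both new stereocentres (2R,3S) with furyl and hydroxyl syn, as needed for C3 and C2 of the target.

**Step 7**
Reactants: 11 Evans syn aldol adduct
Product: 12 (1S,2R)-2-(4-allylfuran-2-yl)-1-[3-methoxy-4-(methoxymethoxy)phenyl]propane-1,3-diol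
Conditions: LiBH4 (2 equiv), MeOH (2 equiv), THF, 0 °C
Reagents that add atoms: none
Why: Reductive cleavage of the N-acyl oxazolidinone by LiBH4 gives the primary alcohol and returns the auxiliary, and the cold, weakly basic conditions should avoid retro-aldol and epimerisation at the furyl-bearing carbon.

**Step 8**
Reactants: 12 (1S,2R)-diol; 13 eugenol (1.1 equiv)
Product: 14 (1S,2R)-2-(4-allylfuran-2-yl)-3-(4-allyl-2-methoxyphenoxy)-1-[3-methoxy-4-(methoxymethoxy)phenyl]propan-1-ol
Conditions: PPh3 (1.3 equiv), DIAD (1.3 equiv), toluene, 0 °C to rt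
Reagents that add atoms: none
Why: Mitsunobu etherification activates the unhindered primary hydroxyl much faster than the hindered secondary benzylic one, and the phenoxide displaces at a CH2 carbon, so no stereocentre is involved.

**Step 9**
Reactants: 14 (1S,2R)-alcohol; 15 trichloroethylene (1.1 equiv)
Product: 19 4-allyl-1-{[(2R,3S)-2-(4-allylfuran-2-yl)-3-(ethynyloxy)-3-(3-methoxy-4-(methoxymethoxy)phenyl)propyl]oxy}-2-methoxybenzene (ethynyl ether of 14), via dichlorovinyl ether 16 (not isolated), via chloroethynyl ether 17 (not isolated), via lithium acetylide 18 (not isolated)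
Conditions: KH (1.5 equiv), THF, 0 °C; 15, −50 °C to rt; n-BuLi (2.4 equiv), −78 to −40 °C; MeOH, −78 °C; cold work-up, used at once
Reagents that add atoms: none
Why: One-pot alkynyl ether synthesis from an alcohol and trichloroethylene: the potassium alkoxide adds to dichloroacetylene released in situ, n-BuLi then eliminates HCl and exchanges the remaining chlorine for lithium, and methanol protonates the acetylide; the C–O bond at the carbinol carbon is never broken, so its configuration is kept.

**Step 10**
Reactants: 19 ethynyl ether of 14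
Product: 22 (2S,3R)-5-allyl-3-[(4-allyl-2-methoxyphenoxy)methyl]-2-[3-methoxy-4-(methoxymethoxy)phenyl]-2,3-dihydrobenzofuran-7-ol, via oxepine 20 (not isolated), via arene oxide 21 (not isolated)
Conditions: Ph3PAuNTf2 (3 mol %), 4 Å MS, CH2Cl2, −20 °C to rt
Reagents that add atoms: none
Why: Cationic monovalent gold binds the polarised alkynyl ether and makes its oxygen-bearing carbon (future C7a) ketenium-like; the furan attacks it through the C2'=C3' bond at the tethered carbon (5-exo-dig, closing the dihydrofuran ring) to give a cyclopropyl gold carbene that opens to a (Z)-dienal gold carbene. The aldehyde oxygen adds to the carbene carbon (C7–O) as gold leaves, giving oxepine 20, whose disrotatory six-electron electrocyclisation forms C6–C7 and so closes ring A as arene oxide 21. The oxide opens at C6–O because the resulting cation is delocalised onto C7a and stabilised by O1, and loss of the C7 proton gives the C7 phenol. The closest known reaction type is the gold-catalysed furan–yne phenol synthesis, which has been run on 2-(furan-2-yl)ethyl alkynyl ethers to give 7-hydroxy-2,3-dihydrobenzofurans. No stereocentre is created: C2 and C3 are spectators with no bond broken, so the syn arrangement of 19 becomes the trans ring of 22. The step needs alkyne-over-alkene and furan-over-arene selectivity and 7- over 6-hydroxylation; these rest on the far higher affinity of gold for the electron-rich alkynyl ether, on the much greater nucleophilicity of the furan than of the guaiacyl ring for the same 5-exo mode, and on the O1 donor, while the low temperature keeps the benzylic C2–O bond from ionising.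

**Step 11**
Reactants: 22 C7 phenol
Product: 23 (2S,3R)-5-allyl-3-[(4-allyl-2-methoxyphenoxy)methyl]-7-methoxy-2-[3-methoxy-4-(methoxymethoxy)phenyl]-2,3-dihydrobenzofuran
Conditions: MeI (3 equiv), K2CO3 (2 equiv), acetone, 40 °C
Reagents that add atoms: iodomethane, CI
Why: Williamson methylation of the only free phenol; the MOM ether, the allyl groups and both stereocentres are inert to carbonate.

**Step 12**
Reactants: 23 MOM-protected 7-methyl ether
Product: 24 4-{(2S,3R)-5-allyl-3-[(4-allyl-2-methoxyphenoxy)methyl]-7-methoxy-2,3-dihydrobenzofuran-2-yl}-2-methoxyphenol (target)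
Conditions: 3 M aq HCl/MeOH (1:9), 40 °C
Reagents that add atoms: none
Why: Acid-catalysed acetal exchange removes the MOM group as dimethoxymethane under conditions that leave aryl methyl ethers and allyl groups intact; any reversible ionisation at C2 should return the more stable trans ring.

## Compound list

1 | 4-bromofuran-2-carbaldehyde | O=Cc1cc(Br)co1 | starting material
2 | 4-allylfuran-2-carbaldehyde | O=Cc1cc(CC=C)co1 | intermediate
3 | 4-allyl-2-(2,2-dibromovinyl)furan | BrC(Br)=Cc1cc(CC=C)co1 | intermediate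
4 | (S)-4-benzyloxazolidin-2-one | O=C1N[C@@H](Cc2ccccc2)CO1 | starting material
5 | (S)-3-[(4-allylfuran-2-yl)ethynyl]-4-benzyloxazolidin-2-one | C=CCc1coc(C#CN2[C@@H](Cc3ccccc3)COC2=O)c1 | intermediate
6 | (S)-3-[(4-allylfuran-2-yl)acetyl]-4-benzyloxazolidin-2-one | C=CCc1coc(CC(=O)N2[C@@H](Cc3ccccc3)COC2=O)c1 | intermediate
7 | vanillin | COc1cc(C=O)ccc1O | starting material
8 | 3-methoxy-4-(methoxymethoxy)benzaldehyde | COCOc1ccc(C=O)cc1OC | intermediate
9 | dibutylboron (Z)-enolate of 6 (not isolated) | CCCCB(CCCC)O/C(=C\c1cc(CC=C)co1)N1[C@@H](Cc2ccccc2)COC1=O | intermediate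
10 | O-dibutylboryl aldolate of 11 (not isolated) | O=C(N1[C@@H](Cc2ccccc2)COC1=O)[C@H]([C@H](OB(CCCC)CCCC)c1ccc(OCOC)c(OC)c1)c1cc(CC=C)co1 | intermediate
11 | (S)-4-benzyl-3-[(2R,3S)-2-(4-allylfuran-2-yl)-3-hydroxy-3-(3-methoxy-4-(methoxymethoxy)phenyl)propanoyl]oxazolidin-2-one | O=C(N1[C@@H](Cc2ccccc2)COC1=O)[C@H]([C@H](O)c1ccc(OCOC)c(OC)c1)c1cc(CC=C)co1 | intermediate
12 | (1S,2R)-2-(4-allylfuran-2-yl)-1-[3-methoxy-4-(methoxymethoxy)phenyl]propane-1,3-diol | OC[C@H]([C@H](O)c1ccc(OCOC)c(OC)c1)c1cc(CC=C)co1 | intermediate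
13 | eugenol (4-allyl-2-methoxyphenol) | C=CCc1ccc(O)c(OC)c1 | starting material
14 | (1S,2R)-2-(4-allylfuran-2-yl)-3-(4-allyl-2-methoxyphenoxy)-1-[3-methoxy-4-(methoxymethoxy)phenyl]propan-1-ol | C=CCc1ccc(OC[C@H]([C@H](O)c2ccc(OCOC)c(OC)c2)c2cc(CC=C)co2)c(OC)c1 | intermediate
15 | trichloroethylene | ClC=C(Cl)Cl | starting material
16 | (E)-1,2-dichlorovinyl ether of 14 (not isolated) | C=CCc1ccc(OC[C@H]([C@H](O/C(Cl)=C\Cl)c2ccc(OCOC)c(OC)c2)c2cc(CC=C)co2)c(OC)c1 | intermediate
17 | chloroethynyl ether of 14 (not isolated) | C=CCc1ccc(OC[C@H]([C@H](OC#CCl)c2ccc(OCOC)c(OC)c2)c2cc(CC=C)co2)c(OC)c1 | intermediate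
18 | lithium acetylide of 19 (not isolated) | C=CCc1ccc(OC[C@H]([C@H](OC#C[Li])c2ccc(OCOC)c(OC)c2)c2cc(CC=C)co2)c(OC)c1 | intermediate
19 | ethynyl ether of 14: 4-allyl-1-{[(2R,3S)-2-(4-allylfuran-2-yl)-3-(ethynyloxy)-3-(3-methoxy-4-(methoxymethoxy)phenyl)propyl]oxy}-2-methoxybenzene | C=CCc1ccc(OC[C@H]([C@H](OC#C)c2ccc(OCOC)c(OC)c2)c2cc(CC=C)co2)c(OC)c1 | intermediate
20 | dihydrofuran-fused oxepine (oxepine oxygen between C6 and C7; C7=C7a, C3a=C4, C5=C6; substituents and configuration at C2 and C3 as in 22; not isolated) | C=CCc1ccc(OC[C@H]2C3=CC(CC=C)=COC=C3O[C@@H]2c2ccc(OCOC)c(OC)c2)c(OC)c1 | intermediate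
21 | ring A 6,7-arene oxide (epoxide across C6–C7; C3a=C7a, C4=C5; mixture at the epoxide carbons; not isolated) | C=CCc1ccc(OC[C@H]2C3=C(O[C@@H]2c2ccc(OCOC)c(OC)c2)C2OC2C(CC=C)=C3)c(OC)c1 | intermediate
22 | (2S,3R)-5-allyl-3-[(4-allyl-2-methoxyphenoxy)methyl]-2-[3-methoxy-4-(methoxymethoxy)phenyl]-2,3-dihydrobenzofuran-7-ol | C=CCc1ccc(OC[C@H]2c3cc(CC=C)cc(O)c3O[C@@H]2c2ccc(OCOC)c(OC)c2)c(OC)c1 | intermediate
23 | (2S,3R)-5-allyl-3-[(4-allyl-2-methoxyphenoxy)methyl]-7-methoxy-2-[3-methoxy-4-(methoxymethoxy)phenyl]-2,3-dihydrobenzofuran | C=CCc1ccc(OC[C@H]2c3cc(CC=C)cc(OC)c3O[C@@H]2c2ccc(OCOC)c(OC)c2)c(OC)c1 | intermediate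
24 | 4-{(2S,3R)-5-allyl-3-[(4-allyl-2-methoxyphenoxy)methyl]-7-methoxy-2,3-dihydrobenzofuran-2-yl}-2-methoxyphenol (CNP0138854.1) | C=CCc1ccc(OC[C@H]2c3cc(CC=C)cc(OC)c3O[C@@H]2c2ccc(O)c(OC)c2)c(OC)c1 | target

## Step count and risks

Total step count: 12. Longest linear sequence: 11 steps (steps 1 to 4 and 6 to 12, from 1); step 5 is a one-step side branch.

**Step 10 (key step).** The gold-activated alkynyl ether sits on an electron-rich benzylic carbon. The C2–O bond may ionise before the furan closes, which would cost configuration at C2 or fragment the molecule; hydration of the alkynyl ether or attack by the guaiacyl ring are further possible drains.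
Fallback: take ring A from eugenol as an intact benzene ring and form O1–C2 last. The fallback sets out from eugenol 13 and returns to the route at the target 24.
- Magnesium-mediated ortho-formylation of 13 (MgCl2, Et3N, paraformaldehyde, MeCN, reflux) should give 5-allyl-2-hydroxy-3-methoxybenzaldehyde F1, which is protected (MOMCl, iPr2NEt) as 5-allyl-3-methoxy-2-(methoxymethoxy)benzaldehyde F2.
- The sequence of steps 2 to 4 (CBr4, PPh3; then CuI, MeNHCH2CH2NHMe, Cs2CO3 with 4; then TsOH·H2O in wet MeCN) leads through the dibromoalkene F3 and the ynamide F4 to the arylacetyl oxazolidinone F5.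
- Evans syn aldol of F5 with 8 (Bu2BOTf, iPr2NEt) gives the aldol adduct F6, LiBH4 gives the diol F7, and Mitsunobu etherification with 13 gives the aryl ether F8.
- Methanolic HCl at 40 °C then removes both MOM groups and closes the ring. The p-hydroxybenzylic cation is captured by the ring A phenol; C3 keeps the configuration set in the aldol and C2 settles trans to it under thermodynamic control, giving 24 directly.

**Step 9.** The strongly basic sequence may isomerise the allyl groups to propenyl groups or metalate the furan or the MOM-bearing ring. The secondary benzylic alkynyl ether may also be lost on isolation by retro-ene or sigmatropic pathways.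
Fallback: build the alkyne carbon by carbonyl olefination instead of alkoxide addition to dichloroacetylene; from 14 back to 19. Formylation (acetic formic anhydride, pyridine, 0 °C) gives the formate F9. Wittig-type dichloromethylenation of the formate carbonyl (PPh3, CCl4, THF, 60 °C) gives the 2,2-dichlorovinyl ether F10. n-BuLi (2.2 equiv, −78 °C) then effects elimination and chlorine–lithium exchange to the same lithium acetylide 18, and methanol gives 19. This avoids KH and free dichloroacetylene.

**Step 8.** Site selectivity may be poor: the electron-rich secondary benzylic hydroxyl may be activated and ionise or eliminate, or displace the activated primary centre to give an oxetane.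
Fallback: mask the secondary hydroxyl before the auxiliary is removed; from 11 back to 14. Silylation (TESOTf, 2,6-lutidine, CH2Cl2, −78 °C) gives the triethylsilyl ether F11. LiBH4 gives the primary alcohol F12, Mitsunobu etherification with 13 gives the silylated aryl ether F13, and TBAF in THF at 0 °C gives 14.

## Further compounds

F1 | step 10 | 5-allyl-2-hydroxy-3-methoxybenzaldehyde | C=CCc1cc(C=O)c(O)c(OC)c1
F2 | step 10 | 5-allyl-3-methoxy-2-(methoxymethoxy)benzaldehyde | C=CCc1cc(C=O)c(OCOC)c(OC)c1
F3 | step 10 | 5-allyl-1-(2,2-dibromovinyl)-3-methoxy-2-(methoxymethoxy)benzene | C=CCc1cc(C=C(Br)Br)c(OCOC)c(OC)c1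
F4 | step 10 | (S)-3-{[5-allyl-3-methoxy-2-(methoxymethoxy)phenyl]ethynyl}-4-benzyloxazolidin-2-one | C=CCc1cc(C#CN2[C@@H](Cc3ccccc3)COC2=O)c(OCOC)c(OC)c1
F5 | step 10 | (S)-3-{[5-allyl-3-methoxy-2-(methoxymethoxy)phenyl]acetyl}-4-benzyloxazolidin-2-one | C=CCc1cc(CC(=O)N2[C@@H](Cc3ccccc3)COC2=O)c(OCOC)c(OC)c1
F6 | step 10 | (S)-4-benzyl-3-{(2S,3S)-2-[5-allyl-3-methoxy-2-(methoxymethoxy)phenyl]-3-hydroxy-3-[3-methoxy-4-(methoxymethoxy)phenyl]propanoyl}oxazolidin-2-one | O=C(N1[C@@H](Cc2ccccc2)COC1=O)[C@H]([C@H](O)c1ccc(OCOC)c(OC)c1)c1cc(CC=C)cc(OC)c1OCOC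
F7 | step 10 | (1S,2R)-2-[5-allyl-3-methoxy-2-(methoxymethoxy)phenyl]-1-[3-methoxy-4-(methoxymethoxy)phenyl]propane-1,3-diol | OC[C@H]([C@H](O)c1ccc(OCOC)c(OC)c1)c1cc(CC=C)cc(OC)c1OCOC
F8 | step 10 | (1S,2R)-2-[5-allyl-3-methoxy-2-(methoxymethoxy)phenyl]-3-(4-allyl-2-methoxyphenoxy)-1-[3-methoxy-4-(methoxymethoxy)phenyl]propan-1-ol | C=CCc1ccc(OC[C@H]([C@H](O)c2ccc(OCOC)c(OC)c2)c2cc(CC=C)cc(OC)c2OCOC)c(OC)c1
F9 | step 9 | formate ester of 14 | C=CCc1ccc(OC[C@H]([C@H](OC=O)c2ccc(OCOC)c(OC)c2)c2cc(CC=C)co2)c(OC)c1
F10 | step 9 | 2,2-dichlorovinyl ether of 14 | C=CCc1ccc(OC[C@H]([C@H](OC=C(Cl)Cl)c2ccc(OCOC)c(OC)c2)c2cc(CC=C)co2)c(OC)c1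
F11 | step 8 | triethylsilyl ether of 11 | O=C(N1[C@@H](Cc2ccccc2)COC1=O)[C@H]([C@H](O[Si](CC)(CC)CC)c1ccc(OCOC)c(OC)c1)c1cc(CC=C)co1
F12 | step 8 | (2R,3S)-2-(4-allylfuran-2-yl)-3-[3-methoxy-4-(methoxymethoxy)phenyl]-3-(triethylsilyloxy)propan-1-ol | OC[C@H]([C@H](O[Si](CC)(CC)CC)c1ccc(OCOC)c(OC)c1)c1cc(CC=C)co1
F13 | step 8 | triethylsilyl ether of 14 | C=CCc1ccc(OC[C@H]([C@H](O[Si](CC)(CC)CC)c2ccc(OCOC)c(OC)c2)c2cc(CC=C)co2)c(OC)c1
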